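## Retrosynthetic overview

1. Target 4 ⇒ C14–C15 disconnection: α-hydroxy aldehyde 3 (C14, electrophile) plus an acetoxymethyl carbanion (C15, an oxygen-bearing carbon used with reversed polarity as AcOCH2ZnBr). Two natively electrophilic carbons are joined, and C14 is set in the same event by Cram-chelate control from the C13 carbinol.
2. 3 ⇒ sclareol 1 by ozonolytic excision of C15; C13 is quaternary and cannot epimerise.
3. No ring is formed: rings A and B (trans-decalin) and the stereocentres C5, C8, C9, C10 and C13 come intact with sclareol; only C14 is created.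

Assumption: the target is read as (13R,14R)-8α,13,14-trihydroxylabdan-15-yl acetate with the ring stereochemistry of natural sclareol, and bromomethyl acetate and zinc are treated as reagents, so sclareol is the only numbered starting material.

## Route

Step 1
Reactants: 1 sclareol, (13R)-labd-14-ene-8α,13-diol
Product: 3 (13R)-8α,13-dihydroxy-15-norlabdan-14-al, via secondary ozonide 2 (not isolated)
Conditions: O3, CH2Cl2, −78 °C, to the end point; N2 purge; PPh3 (1.2 equiv), −78 °C → rt; short silica plug to remove Ph3P=O
Reagents that add atoms: ozone, O=[O+][O-]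
Why: Criegee ozonolysis cleaves the only C=C bond of 1, PPh3 reduces the 1,2,4-trioxolane 2 to aldehyde 3 plus formaldehyde, and C13 has no α-hydrogen, so the five stereocentres of 1 pass through unchanged and no new one remains in 3.

Step 2
Reactants: 3 (13R)-8α,13-dihydroxy-15-norlabdan-14-al
Product: 4 (13R,14R)-8α,13,14-trihydroxylabdan-15-yl acetate (CNP0523287.1)
Conditions: BrCH2OAc (4 equiv), Zn dust (6 equiv), LiCl (4 equiv), THF, 0 → 20 °C, 1 h (gives AcOCH2ZnBr·LiCl); separately 3, MgBr2·OEt2 (2.5 equiv), CH2Cl2, −30 °C, 20 min; add the zinc reagent, −30 → 0 °C; sat. aq NH4Cl at 0 °C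
Reagents that add atoms: bromomethyl acetate, CC(=O)OCBr (reacts as (acetoxymethyl)zinc bromide, CC(=O)OC[Zn]Br, made from it with zinc)
Why: Proposed new method: (acetoxymethyl)zinc bromide is a hydroxymethyl-anion (d1) reagent, stabilised by internal C=O→Zn coordination, whose oxygen-bearing carbon is nucleophilic; divalent magnesium holds 3 as the five-membered O13–Mg–O14 Cram chelate and activates the aldehyde, the reagent adds to C14 from the face of the small C13 methyl group (anti to the C12 chain) to give the 13,14-syn diol, which is 14R, and the acetate arrives already on the primary C15 oxygen, its thermodynamically preferred site; the closest known reactions are additions of α-acyloxyalkylzinc and -copper reagents to aldehydes giving 1,2-diol monoesters, MgX2-accelerated 1,2-additions of alkylzinc halides to aldehydes, and Cram-chelate additions of organometallics to α-hydroxy carbonyl compounds.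

## Compound list

1 | sclareol, (13R)-labd-14-ene-8α,13-diol; (1R,2R,4aS,8aS)-1-[(3R)-3-hydroxy-3-methylpent-4-en-1-yl]-2,5,5,8a-tetramethyldecahydronaphthalen-2-ol | C=C[C@](C)(O)CC[C@@H]1[C@@]2(C)CCCC(C)(C)[C@@H]2CC[C@@]1(C)O | starting material

2 | secondary ozonide of sclareol; (2R)-4-[(1R,2R,4aS,8aS)-2-hydroxy-2,5,5,8a-tetramethyldecahydronaphthalen-1-yl]-2-(1,2,4-trioxolan-3-yl)butan-2-ol, both epimers at the trioxolane carbon | C3OOC(O3)[C@](C)(O)CC[C@@H]1[C@@]2(C)CCCC(C)(C)[C@@H]2CC[C@@]1(C)O | intermediate (not isolated)

3 | (13R)-8α,13-dihydroxy-15-norlabdan-14-al; (2R)-2-hydroxy-4-[(1R,2R,4aS,8aS)-2-hydroxy-2,5,5,8a-tetramethyldecahydronaphthalen-1-yl]-2-methylbutanal | O=C[C@](C)(O)CC[C@@H]1[C@@]2(C)CCCC(C)(C)[C@@H]2CC[C@@]1(C)O | intermediate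

4 | (13R,14R)-8α,13,14-trihydroxylabdan-15-yl acetate; (2R,3R)-2,3-dihydroxy-5-[(1R,2R,4aS,8aS)-2-hydroxy-2,5,5,8a-tetramethyldecahydronaphthalen-1-yl]-3-methylpentyl acetate | CC(=O)OC[C@@H](O)[C@](C)(O)CC[C@@H]1[C@@]2(C)CCCC(C)(C)[C@@H]2CC[C@@]1(C)O | target

## Step count and risks

Total step count: 2. Longest linear sequence: 2 (1 → 3 → 4).

The route has only two steps, so both are ranked; step 2 has two independent failure modes and is given twice.

Risk 1, step 2, bond formation. The zinc reagent may be too weak a nucleophile, may decay as a carbenoid, or the acetyl group may move to O14 in the alkoxide stage. The fallback sets out from 3 and comes back at 4; it keeps the same bond and the same reversed polarity but carries the C15 oxygen masked as silicon. Aldehyde 3 is treated with (isopropoxydimethylsilyl)methylmagnesium chloride (4 equiv, THF, 0 °C), a strongly chelating Grignard reagent, to give (13R,14S)-15-(isopropoxydimethylsilyl)labdane-8α,13,14-triol F2. Tamao oxidation (30% H2O2, KF, KHCO3, THF/MeOH, rt) converts it into (13R,14R)-labdane-8α,13,14,15-tetrol F3. AcCl with 2,4,6-collidine in CH2Cl2 at −78 °C then acetylates only the primary hydroxyl to give 4.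

Risk 2, step 2, facial selectivity. The chelate distinguishes only a methyl group from a CH2 chain at C13, so the 14R:14S ratio may be modest; I expect the 14S epimer to need removal by chromatography even in a good case. The fallback sets out from 3 and comes back at 4; it moves control of C14 from the substrate to a catalyst. Step 2 is run as written and the unseparated mixture of 4 and (13R,14S)-8α,13,14-trihydroxylabdan-15-yl acetate F4 is oxidised at the secondary carbinol (SO3·pyridine, DMSO, iPr2NEt, CH2Cl2, 0 °C) to (13R)-8α,13-dihydroxy-14-oxolabdan-15-yl acetate F5. Reduction with 2-methyl-CBS-oxazaborolidine (enantiomer that sets the drawn C14 configuration) and excess BH3·SMe2 (THF, −20 °C, methanolic work-up) should give the 14R alcohol 4, with the tertiary-carbinol side acting as the large group and CH2OAc as the small one.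

Risk 3, step 1, ozonolysis. A tertiary allylic alcohol can give anomalous cleavage of the C13–C14 bond to the 14,15-dinor methyl ketone, and the α-hydroxy aldehyde can dimerise or undergo α-ketol rearrangement on handling. The fallback sets out from 1 and comes back at 3. Dihydroxylation (OsO4 2 mol %, N-methylmorpholine N-oxide, acetone/H2O, rt) gives (13R,14RS)-labdane-8α,13,14,15-tetrol F1; its C14 configuration is irrelevant. Silica-supported NaIO4 (1.05 equiv, CH2Cl2, 0 °C) then cleaves the less hindered secondary–primary 14,15-glycol to give 3.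

Further compounds
F1 | step 1 | (13R,14RS)-labdane-8α,13,14,15-tetrol | OCC(O)[C@](C)(O)CC[C@@H]1[C@@]2(C)CCCC(C)(C)[C@@H]2CC[C@@]1(C)O
F2 | step 2 | (13R,14S)-15-(isopropoxydimethylsilyl)labdane-8α,13,14-triol (14S only because silicon outranks C13; same spatial arrangement as 14R in 4) | CC(C)O[Si](C)(C)C[C@@H](O)[C@](C)(O)CC[C@@H]1[C@@]2(C)CCCC(C)(C)[C@@H]2CC[C@@]1(C)O
F3 | step 2 | (13R,14R)-labdane-8α,13,14,15-tetrol | OC[C@@H](O)[C@](C)(O)CC[C@@H]1[C@@]2(C)CCCC(C)(C)[C@@H]2CC[C@@]1(C)O
F4 | step 2 | (13R,14S)-8α,13,14-trihydroxylabdan-15-yl acetate | CC(=O)OC[C@H](O)[C@](C)(O)CC[C@@H]1[C@@]2(C)CCCC(C)(C)[C@@H]2CC[C@@]1(C)O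
F5 | step 2 | (13R)-8α,13-dihydroxy-14-oxolabdan-15-yl acetate | CC(=O)OCC(=O)[C@](C)(O)CC[C@@H]1[C@@]2(C)CCCC(C)(C)[C@@H]2CC[C@@]1(C)O
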